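**Strategy.** The trans-decalin is disconnected at C5–C10 and C8–C9. A catalytic enantioselective intramolecular Diels–Alder reaction of an acyclic trienal then closes rings A and B together and sets C5, C8, C9 and C10 in one operation. The step exploits one feature: the quaternary C10 methyl, the trans C5 hydrogen and the C9 carbon substituent cis to that methyl are the endo adduct of an (E)-3-methyl enal (C9=C10, formyl carbon C11) and a C5–C8 dienyl ester joined through C1–C4. The precursor is a dimethyl malonate (future C4, non-stereogenic) bearing the (E)-enal chain and a (1E,3E)-4-pivaloyloxybutadienyl group. The C8 oxygen later becomes the exocyclic methylene.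

Key step: step 9

Assumption and correction: labdane numbering is used (C18 = 4α, C19 = 4β) and the target is read as the 4α-CO2Me/4β-CH3, 13S isomer; the chain beyond C11 has five carbons (C12–C16), so the glutarate-derived Wittig salt is shortened by one carbon (step 11); the catalyst antipodes in steps 9 and 10 are assigned from the accepted face-selectivity models, from memory, and would be exchanged for their mirror-image or pseudo-enantiomeric forms if a first run showed the opposite sense.

**Step 1**
Reactants: 1 5-chloropent-1-yne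
Product: 3 (E)-6-chloro-3-methylhex-2-en-1-ol, via alkenylalane 2 (not isolated)
Conditions: Me3Al (2 equiv), Cp2ZrCl2 (0.2 equiv), CH2Cl2, 0 °C → rt; then (CH2O)n, THF, 0 °C → rt; aq. HCl
Reagents that add atoms: trimethylaluminium C[Al](C)C; formaldehyde (as paraformaldehyde) C=O
Why: Zirconium-catalysed carboalumination (Negishi) adds CH3 and Al syn across the terminal alkyne with aluminium on the terminal carbon, and hydroxymethylation of the alkenylalane with retention fixes the E trisubstituted alkene (future C9=C10 with C20 and C11).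

**Step 2**
Reactants: 3 (E)-6-chloro-3-methylhex-2-en-1-ol
Product: 4 tert-butyl{[(E)-6-chloro-3-methylhex-2-en-1-yl]oxy}dimethylsilane
Conditions: TBSCl, imidazole, DMF, rt
Reagents that add atoms: tert-butyldimethylsilyl chloride CC(C)(C)[Si](C)(C)Cl
Why: Standard silylation of a primary allylic alcohol masks the C11 oxygen through the basic and palladium-mediated steps.

**Step 3**
Reactants: 5 dimethyl malonate; 4 tert-butyl{[(E)-6-chloro-3-methylhex-2-en-1-yl]oxy}dimethylsilane
Product: 7 dimethyl 2-[(E)-6-(tert-butyldimethylsilyloxy)-4-methylhex-4-en-1-yl]malonate, via sodium malonate enolate 6 (not isolated)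
Conditions: 5 (3 equiv), NaH (2.5 equiv), THF/DMF, 0 °C; then 4, NaI (0.2 equiv), 65 °C
Reagents that add atoms: none
Why: Malonic ester alkylation, in which the enolate displaces the primary chloride (iodide exchange in situ, Finkelstein) and the excess of malonate suppresses dialkylation, joins C3 to the future C4.

**Step 4**
Reactants: 7 dimethyl 2-[(E)-6-(tert-butyldimethylsilyloxy)-4-methylhex-4-en-1-yl]malonate; 8 2-vinyloxirane (butadiene monoxide, racemic)
Product: 9 dimethyl 2-[(E)-4-hydroxybut-2-en-1-yl]-2-[(E)-6-(tert-butyldimethylsilyloxy)-4-methylhex-4-en-1-yl]malonate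
Conditions: 8 (1.5 equiv), Pd(PPh3)4 (3 mol%), THF, 0 °C → rt
Reagents that add atoms: none
Why: Tsuji–Trost alkylation, in which zerovalent palladium opens the vinyl epoxide to a π-allyl alkoxide that deprotonates the malonate and the bulky tertiary carbanion attacks the distal allyl terminus, should give the linear E allylic alcohol (C5–C8) without any metathesis step that could ring-close onto the C9=C10 alkene.

**Step 5**
Reactants: 9 dimethyl 2-[(E)-4-hydroxybut-2-en-1-yl]-2-[(E)-6-(tert-butyldimethylsilyloxy)-4-methylhex-4-en-1-yl]malonate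
Product: 10 dimethyl 2-[(E)-4-oxobut-2-en-1-yl]-2-[(E)-6-(tert-butyldimethylsilyloxy)-4-methylhex-4-en-1-yl]malonate
Conditions: MnO2 (15 equiv), CH2Cl2, rt
Reagents that add atoms: none
Why: MnO2 oxidation is selective for the allylic alcohol and leaves the silyl ether, the esters and both alkene geometries untouched.

**Step 6**
Reactants: 10 dimethyl 2-[(E)-4-oxobut-2-en-1-yl]-2-[(E)-6-(tert-butyldimethylsilyloxy)-4-methylhex-4-en-1-yl]malonate
Product: 12 dimethyl 2-[(E)-6-(tert-butyldimethylsilyloxy)-4-methylhex-4-en-1-yl]-2-[(1E,3E)-4-(pivaloyloxy)buta-1,3-dien-1-yl]malonate, via potassium dienolate 11 (not isolated)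
Conditions: KOtBu (1.3 equiv), THF, −78 °C; then pivaloyl chloride (1.5 equiv), −78 → −20 °C
Reagents that add atoms: pivaloyl chloride CC(C)(C)C(=O)Cl
Why: γ-Deprotonation of the enal at C5 gives the extended dienolate, which is O-acylated (dienolate O-acylation); reaction through the s-trans enal and the bulk of the quaternary C4 should give the 1E,3E dienyl ester.

**Step 7**
Reactants: 12 dimethyl 2-[(E)-6-(tert-butyldimethylsilyloxy)-4-methylhex-4-en-1-yl]-2-[(1E,3E)-4-(pivaloyloxy)buta-1,3-dien-1-yl]malonate
Product: 13 dimethyl 2-[(E)-6-hydroxy-4-methylhex-4-en-1-yl]-2-[(1E,3E)-4-(pivaloyloxy)buta-1,3-dien-1-yl]malonate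
Conditions: HF·pyridine, pyridine/THF, 0 °C → rt
Reagents that add atoms: none
Why: Buffered fluoride desilylation cleaves the primary silyl ether under conditions that a dienyl pivalate and a malonate tolerate.

**Step 8**
Reactants: 13 dimethyl 2-[(E)-6-hydroxy-4-methylhex-4-en-1-yl]-2-[(1E,3E)-4-(pivaloyloxy)buta-1,3-dien-1-yl]malonate
Product: 14 dimethyl 2-[(4E)-4-methyl-6-oxohex-4-en-1-yl]-2-[(1E,3E)-4-(pivaloyloxy)buta-1,3-dien-1-yl]malonate
Conditions: MnO2 (20 equiv), CH2Cl2, rt; used promptly
Reagents that add atoms: none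
Why: Neutral MnO2 oxidation of the allylic alcohol gives the E enal without acid or base that could hydrolyse the dienyl ester or isomerise the enal.

**Step 9**
Reactants: 14 dimethyl 2-[(4E)-4-methyl-6-oxohex-4-en-1-yl]-2-[(1E,3E)-4-(pivaloyloxy)buta-1,3-dien-1-yl]malonate
Product: 15 dimethyl 9β-formyl-10β-methyl-8β-(pivaloyloxy)-5α-H-trans-decal-6-ene-4,4-dicarboxylate (labdane numbering)
Conditions: (3aR)-3,3-diphenyl-1-(2-methylphenyl)tetrahydro-1H,3H-pyrrolo[1,2-c][1,3,2]oxazaborole (20 mol%), (CF3SO2)2NH (18 mol%), CH2Cl2, −40 → −10 °C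
Reagents that add atoms: none
Why: Proposed new method: the cationic boron Lewis acid binds the formyl oxygen (syn to the formyl hydrogen, with a formyl C–H···O contact to the ring oxygen) and lowers the enal LUMO, so that a concerted but asynchronous [4+2] takes place in which the nucleophilic C5 terminus of the 1-acyloxydiene bonds to the β-carbon C10 ahead of C8–C9; the closest known reactions are oxazaborolidinium-catalysed Diels–Alder reactions of α-substituted and β-monosubstituted enals (inter- and intramolecular) and Me2AlCl-promoted cyclisations of deca-1,7,9-trienals to trans-decalins, but a β,β-disubstituted enal paired with a 1-acyloxydiene is without precedent. Ring A is closed by the C5–C10 bond through the four-carbon C1–C4 tether held in a chair, and ring B is the cyclohexene created by the cycloaddition itself (C5–C10 plus C8–C9). The trans ring fusion (5α-H, 10β-CH3) follows from the endo position of the complexed formyl group combined with the chair tether, the C9 configuration (formyl cis to the C10 methyl) from the E enal geometry, the C8 configuration (pivalate cis to formyl) from the E,E diene geometry, and the absolute configuration from the catalyst, whose phenyl group shields one enal face so that the diene should add to the C9 Si (C10 Re) face. The step needs endo over exo selectivity and enal-face selectivity; the first is secured by Lewis-acid complexation and the Thorpe–Ingold effect of the non-stereogenic C4 malonate, which adds no diastereomers, and the second rests on the catalyst alone.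

**Step 10**
Reactants: 16 3-methylglutaric anhydride
Product: 17 (S)-5-methoxy-3-methyl-5-oxopentanoic acid
Conditions: MeOH (10 equiv), hydroquinidine anthraquinone-1,4-diyl diether [(DHQD)2AQN, 20 mol%], Et2O, −40 °C
Reagents that add atoms: methanol CO
Why: Alkaloid-catalysed (general-base) methanolysis that selects one enantiotopic carbonyl of the prochiral anhydride sets the future C13 stereocentre, the free-acid arm being the one shortened next.

**Step 11**
Reactants: 17 (S)-5-methoxy-3-methyl-5-oxopentanoic acid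
Product: 18 methyl (R)-4-bromo-3-methylbutanoate
Conditions: HgO (0.6 equiv), Br2 (1.1 equiv), BrCCl3, 75 °C, dark
Reagents that add atoms: bromine BrBr
Why: Hunsdiecker bromodecarboxylation (HgO variant) through the acyl hypobromite and a primary radical removes one carboxyl carbon, so that the fragment holds exactly C12–C16, and does not touch the stereocentre (the descriptor changes by priority only).

**Step 12**
Reactants: 18 methyl (R)-4-bromo-3-methylbutanoate
Product: 19 [(R)-4-methoxy-2-methyl-4-oxobutyl]triphenylphosphonium bromide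
Conditions: PPh3 (1.1 equiv), MeCN, reflux
Reagents that add atoms: triphenylphosphine c1ccc(cc1)P(c1ccccc1)c1ccccc1
Why: SN2 quaternisation of triphenylphosphine by the primary bromide gives the Wittig salt.

**Step 13**
Reactants: 15 dimethyl 9β-formyl-10β-methyl-8β-(pivaloyloxy)-5α-H-trans-decal-6-ene-4,4-dicarboxylate; 19 [(R)-4-methoxy-2-methyl-4-oxobutyl]triphenylphosphonium bromide
Product: 21 trimethyl (11Z,13R)-8β-(pivaloyloxy)-17-norlabda-6,11-diene-15,18,19-trioate, via phosphorus ylide 20 (not isolated)
Conditions: 19 (1.8 equiv), NaN(SiMe3)2 (1.7 equiv), THF, −78 → 0 °C; then 15, −78 °C → rt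
Reagents that add atoms: none
Why: Wittig olefination with the non-stabilised ylide should add to the hindered aldehyde faster than it deprotonates C9 and give mainly the Z alkene, whose geometry is irrelevant because it is hydrogenated next; C13 arrives intact (13R here only through a priority change).

**Step 14**
Reactants: 21 trimethyl (11Z,13R)-8β-(pivaloyloxy)-17-norlabda-6,11-diene-15,18,19-trioate
Product: 22 trimethyl (13S)-8β-(pivaloyloxy)-17-norlabdane-15,18,19-trioate
Conditions: H2 (3 atm), PtO2 (10 mol%), EtOAc, rt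
Reagents that add atoms: none
Why: Heterogeneous hydrogenation saturates C6=C7 and C11=C12 without creating a stereocentre, platinum being chosen over palladium to avoid allylic C8–O hydrogenolysis and double-bond migration toward C9 or C13.

**Step 15**
Reactants: 22 trimethyl (13S)-8β-(pivaloyloxy)-17-norlabdane-15,18,19-trioate
Product: 23 (13S)-8β-hydroxy-19-methoxy-19-oxo-17-norlabdane-15,18-dioic acid
Conditions: KOH (10 equiv), MeOH/H2O (4:1), 70 °C; then aq. HCl, 0 °C
Reagents that add atoms: potassium hydroxide [K+].[OH-]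
Why: Saponification (acyl–oxygen cleavage) removes the primary C15 ester, the equatorial 4α ester and the pivalate, whereas the 4β ester, axial, 1,3-diaxial to the C10 methyl and flanked by the new carboxylate, should resist; this steric discrimination makes C4 stereogenic in the required sense.

**Step 16**
Reactants: 23 (13S)-8β-hydroxy-19-methoxy-19-oxo-17-norlabdane-15,18-dioic acid
Product: 24 (13S)-19-methoxy-8,19-dioxo-17-norlabdane-15,18-dioic acid
Conditions: CrO3, H2SO4, acetone, 0 °C
Reagents that add atoms: none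
Why: Jones oxidation converts the axial secondary alcohol into the C8 ketone in the presence of free acids and removes the C8 stereocentre.

**Step 17**
Reactants: 24 (13S)-19-methoxy-8,19-dioxo-17-norlabdane-15,18-dioic acid
Product: 25 (13S)-19-methoxy-19-oxolabd-8(17)-ene-15,18-dioic acid
Conditions: Ph3PCH3Br (6 equiv), KOtBu (8 equiv), THF, rt → 60 °C; then dilute HCl, 0 °C
Reagents that add atoms: methyltriphenylphosphonium bromide C[P+](c1ccccc1)(c1ccccc1)c1ccccc1.[Br-]
Why: Wittig methylenation with excess ylide on the dicarboxylate installs C17, and any base-induced epimerisation at C9 converges on the equatorial, desired side chain.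

**Step 18**
Reactants: 25 (13S)-19-methoxy-19-oxolabd-8(17)-ene-15,18-dioic acid
Product: 26 (13S)-19-hydroxylabd-8(17)-ene-15,18-dioic acid
Conditions: LiEt3BH (8 equiv), THF, 0 → 60 °C; then dilute HCl, 0 °C
Reagents that add atoms: none
Why: Nucleophilic hydride reduction, in which LiEt3BH first turns both acids into unreactive lithium carboxylates (releasing Et3B, which does not hydroborate the alkene) and then reduces the remaining axial ester to the 19-alcohol.

**Step 19**
Reactants: 26 (13S)-19-hydroxylabd-8(17)-ene-15,18-dioic acid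
Product: 27 dimethyl (13S)-19-hydroxylabd-8(17)-ene-15,18-dioate
Conditions: MeI (5 equiv), K2CO3 (3 equiv), DMF, rt
Reagents that add atoms: iodomethane CI
Why: Carboxylate O-alkylation (SN2 on iodomethane) esterifies both acids, the hindered C18 acid included, and leaves the neopentyl alcohol free.

**Step 20**
Reactants: 27 dimethyl (13S)-19-hydroxylabd-8(17)-ene-15,18-dioate
Product: 28 dimethyl (13S)-19-[(1H-imidazol-1-ylcarbonothioyl)oxy]labd-8(17)-ene-15,18-dioate
Conditions: 1,1'-thiocarbonyldiimidazole (3 equiv), 4-(dimethylamino)pyridine (0.2 equiv), toluene, 90 °C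
Reagents that add atoms: 1,1'-thiocarbonyldiimidazole S=C(n1ccnc1)n1ccnc1
Why: Thioacylation of the primary alcohol gives the radical precursor for a Barton–McCombie deoxygenation.

**Step 21**
Reactants: 28 dimethyl (13S)-19-[(1H-imidazol-1-ylcarbonothioyl)oxy]labd-8(17)-ene-15,18-dioate
Product: 29 dimethyl (13S)-labd-8(17)-ene-15,18-dioate
Conditions: Bu3SnH (3 equiv), azobisisobutyronitrile (portions), xylene, 130 °C
Reagents that add atoms: none
Why: Barton–McCombie deoxygenation (stannyl radical addition to sulfur, C–O fragmentation to the primary C19 radical, hydrogen abstraction) leaves the axial 4β-methyl under neutral conditions that spare the acid-sensitive exocyclic alkene.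

**Step 22**
Reactants: 29 dimethyl (13S)-labd-8(17)-ene-15,18-dioate
Product: 30 (13S)-18-methoxy-18-oxolabd-8(17)-en-15-oic acid (CNP0135192.1)
Conditions: LiOH (4 equiv), THF/MeOH/H2O, rt; then dilute HCl to pH 3, 0 °C
Reagents that add atoms: lithium hydroxide [Li+].[OH-]
Why: Chemoselective saponification hydrolyses the unhindered primary C15 ester at room temperature, whereas the C18 ester on the quaternary C4 is not attacked.

**Compound list**
1 | 5-chloropent-1-yne | C#CCCCCl | starting material
2 | (E)-(5-chloro-2-methylpent-1-en-1-yl)dimethylalane | C[Al](C)/C=C(\C)CCCCl | intermediate (not isolated)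
3 | (E)-6-chloro-3-methylhex-2-en-1-ol | OC/C=C(\C)CCCCl | intermediate
4 | tert-butyl{[(E)-6-chloro-3-methylhex-2-en-1-yl]oxy}dimethylsilane | CC(C)(C)[Si](C)(C)OC/C=C(\C)CCCCl | intermediate
5 | dimethyl malonate | COC(=O)CC(=O)OC | starting material
6 | sodium enolate of dimethyl malonate | [Na+].COC(=O)[CH-]C(=O)OC | intermediate (not isolated)
7 | dimethyl 2-[(E)-6-(tert-butyldimethylsilyloxy)-4-methylhex-4-en-1-yl]malonate | COC(=O)C(CCC/C(C)=C/CO[Si](C)(C)C(C)(C)C)C(=O)OC | intermediate
8 | 2-vinyloxirane (butadiene monoxide, racemic) | C=CC1CO1 | starting material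
9 | dimethyl 2-[(E)-4-hydroxybut-2-en-1-yl]-2-[(E)-6-(tert-butyldimethylsilyloxy)-4-methylhex-4-en-1-yl]malonate | COC(=O)C(C/C=C/CO)(CCC/C(C)=C/CO[Si](C)(C)C(C)(C)C)C(=O)OC | intermediate
10 | dimethyl 2-[(E)-4-oxobut-2-en-1-yl]-2-[(E)-6-(tert-butyldimethylsilyloxy)-4-methylhex-4-en-1-yl]malonate | COC(=O)C(C/C=C/C=O)(CCC/C(C)=C/CO[Si](C)(C)C(C)(C)C)C(=O)OC | intermediate
11 | potassium (1E,3E)-dienolate of 10 | [K+].[O-]/C=C/C=C/C(CCC/C(C)=C/CO[Si](C)(C)C(C)(C)C)(C(=O)OC)C(=O)OC | intermediate (not isolated)
12 | dimethyl 2-[(E)-6-(tert-butyldimethylsilyloxy)-4-methylhex-4-en-1-yl]-2-[(1E,3E)-4-(pivaloyloxy)buta-1,3-dien-1-yl]malonate | COC(=O)C(/C=C/C=C/OC(=O)C(C)(C)C)(CCC/C(C)=C/CO[Si](C)(C)C(C)(C)C)C(=O)OC | intermediate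
13 | dimethyl 2-[(E)-6-hydroxy-4-methylhex-4-en-1-yl]-2-[(1E,3E)-4-(pivaloyloxy)buta-1,3-dien-1-yl]malonate | COC(=O)C(/C=C/C=C/OC(=O)C(C)(C)C)(CCC/C(C)=C/CO)C(=O)OC | intermediate
14 | dimethyl 2-[(4E)-4-methyl-6-oxohex-4-en-1-yl]-2-[(1E,3E)-4-(pivaloyloxy)buta-1,3-dien-1-yl]malonate (trienal, key-step precursor) | O=C/C=C(\C)CCCC(C(=O)OC)(C(=O)OC)/C=C/C=C/OC(=O)C(C)(C)C | intermediate
15 | dimethyl 9β-formyl-10β-methyl-8β-(pivaloyloxy)-5α-H-trans-decal-6-ene-4,4-dicarboxylate (key-step product) | CC(C)(C)C(=O)O[C@H]1C=C[C@@H]2[C@](C)(CCCC2(C(=O)OC)C(=O)OC)[C@H]1C=O | intermediate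
16 | 3-methylglutaric anhydride | CC1CC(=O)OC(=O)C1 | starting material
17 | (S)-5-methoxy-3-methyl-5-oxopentanoic acid | OC(=O)C[C@H](C)CC(=O)OC | intermediate
18 | methyl (R)-4-bromo-3-methylbutanoate | BrC[C@H](C)CC(=O)OC | intermediate
19 | [(R)-4-methoxy-2-methyl-4-oxobutyl]triphenylphosphonium bromide | c1ccccc1[P+](c1ccccc1)(c1ccccc1)C[C@H](C)CC(=O)OC.[Br-] | intermediate
20 | methyl (R)-3-methyl-4-(triphenyl-λ5-phosphanylidene)butanoate (ylide) | c1ccccc1P(c1ccccc1)(c1ccccc1)=C[C@H](C)CC(=O)OC | intermediate (not isolated)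
21 | trimethyl (11Z,13R)-8β-(pivaloyloxy)-17-norlabda-6,11-diene-15,18,19-trioate | CC(C)(C)C(=O)O[C@H]1C=C[C@@H]2[C@](C)(CCCC2(C(=O)OC)C(=O)OC)[C@H]1/C=C\[C@H](C)CC(=O)OC | intermediate
22 | trimethyl (13S)-8β-(pivaloyloxy)-17-norlabdane-15,18,19-trioate | CC(C)(C)C(=O)O[C@H]1CC[C@@H]2[C@](C)(CCCC2(C(=O)OC)C(=O)OC)[C@H]1CC[C@H](C)CC(=O)OC | intermediate
23 | (13S)-8β-hydroxy-19-methoxy-19-oxo-17-norlabdane-15,18-dioic acid (4α-COOH, 4β-CO2Me) | O[C@H]1CC[C@@H]2[C@](C)(CCC[C@@]2(C(=O)OC)C(=O)O)[C@H]1CC[C@H](C)CC(=O)O | intermediate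
24 | (13S)-19-methoxy-8,19-dioxo-17-norlabdane-15,18-dioic acid | O=C1CC[C@@H]2[C@](C)(CCC[C@@]2(C(=O)OC)C(=O)O)[C@H]1CC[C@H](C)CC(=O)O | intermediate
25 | (13S)-19-methoxy-19-oxolabd-8(17)-ene-15,18-dioic acid | C=C1CC[C@@H]2[C@](C)(CCC[C@@]2(C(=O)OC)C(=O)O)[C@H]1CC[C@H](C)CC(=O)O | intermediate
26 | (13S)-19-hydroxylabd-8(17)-ene-15,18-dioic acid | C=C1CC[C@@H]2[C@](C)(CCC[C@@]2(CO)C(=O)O)[C@H]1CC[C@H](C)CC(=O)O | intermediate
27 | dimethyl (13S)-19-hydroxylabd-8(17)-ene-15,18-dioate | C=C1CC[C@@H]2[C@](C)(CCC[C@@]2(CO)C(=O)OC)[C@H]1CC[C@H](C)CC(=O)OC | intermediate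
28 | dimethyl (13S)-19-[(1H-imidazol-1-ylcarbonothioyl)oxy]labd-8(17)-ene-15,18-dioate | C=C1CC[C@@H]2[C@](C)(CCC[C@@]2(COC(=S)n3ccnc3)C(=O)OC)[C@H]1CC[C@H](C)CC(=O)OC | intermediate
29 | dimethyl (13S)-labd-8(17)-ene-15,18-dioate | C=C1CC[C@@H]2[C@](C)(CCC[C@@]2(C)C(=O)OC)[C@H]1CC[C@H](C)CC(=O)OC | intermediate
30 | (13S)-18-methoxy-18-oxolabd-8(17)-en-15-oic acid (4α-CO2Me, 4β-CH3, 5α-H, 9α-H, 10β-CH3), CNP0135192.1 | C=C1CC[C@@H]2[C@](C)(CCC[C@@]2(C)C(=O)OC)[C@H]1CC[C@H](C)CC(=O)O | target

**Step count.** Total: 22 steps. Longest linear sequence: 19 steps (steps 1–9 and 13–22); steps 10–12 make the side-chain salt.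

**Steps most likely to fail**

1. Step 9 (proposed new method). The catalyst may not turn over on the β,β-disubstituted enal, the enal face may be discriminated poorly, or Lewis-acid-induced E/Z isomerisation of the enal may erode the C9 configuration. Fallback with known chemistry, setting out from 14: cyclisation with stoichiometric Me2AlCl (CH2Cl2, −78 → −20 °C), the established achiral promotion of trienal cycloadditions, should give the racemic trans-fused adduct, that is 15 together with its mirror image ent-15 F1. Condensation of the mixture with (1R,2R)-N,N'-dimethyl-1,2-diphenylethane-1,2-diamine (molecular sieves, Et2O, rt) gives two diastereomeric imidazolidines, the aminal of 15 F2 and the aminal of ent-15 F3, which are separated by chromatography or crystallisation. Two-phase hydrolysis of F2 with dilute aqueous HCl at 0 °C returns to the route at 15.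

2. Step 13. The basic ylide may enolise the hindered aldehyde at C9, and loss of pivalic acid across C8–C9 (the C9 hydrogen and the C8 pivalate are trans-diaxial) would then give a conjugated dienal instead of the alkene. Fallback, setting out from 15: the non-basic Takai olefination (CrCl2, CHI3, THF, 0 °C) gives the E vinyl iodide F4. Bromide 18 is converted with zinc dust (I2 cat., N,N-dimethylacetamide, 70 °C) into the alkylzinc bromide F5, and Negishi coupling of F4 with F5 (Pd(PPh3)4, THF, rt) gives the 11E isomer of the coupled triester F6. Hydrogenation of F6 under the conditions of step 14 returns to the route at 22.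

3. Step 18. Hydride delivery to the axial ester may fail because it is shielded by the C10 methyl and repelled by the neighbouring carboxylate. Fallback, setting out from 25: SN2 demethylation of the axial ester (n-PrSLi, HMPA, rt) gives the triacid F7. Mild Fischer esterification (MeOH, p-toluenesulfonic acid cat., rt) esterifies only the C15 and the equatorial C18 acids and leaves the axial C19 acid, giving the dimethyl ester acid F8. Its conversion with 1-chloro-N,N,2-trimethylprop-1-en-1-amine (CH2Cl2, 0 °C) gives the acid chloride F9, and reduction with NaBH4 (THF, −20 °C) returns to the route at 27.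

**Further compounds**
F1 | step 9 | ent-15, mirror image of adduct 15 (second half of the racemate) | CC(C)(C)C(=O)O[C@@H]1C=C[C@H]2[C@@](C)(CCCC2(C(=O)OC)C(=O)OC)[C@@H]1C=O
F2 | step 9 | (4R,5R)-1,3-dimethyl-4,5-diphenylimidazolidin-2-yl aminal of 15 | CC(C)(C)C(=O)O[C@H]1C=C[C@@H]2[C@](C)(CCCC2(C(=O)OC)C(=O)OC)[C@H]1C1N(C)[C@H](c2ccccc2)[C@@H](c2ccccc2)N1C
F3 | step 9 | (4R,5R)-1,3-dimethyl-4,5-diphenylimidazolidin-2-yl aminal of ent-15 | CC(C)(C)C(=O)O[C@@H]1C=C[C@H]2[C@@](C)(CCCC2(C(=O)OC)C(=O)OC)[C@@H]1C1N(C)[C@H](c2ccccc2)[C@@H](c2ccccc2)N1C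
F4 | step 13 | dimethyl 9β-[(E)-2-iodoethenyl]-10β-methyl-8β-(pivaloyloxy)-5α-H-trans-decal-6-ene-4,4-dicarboxylate | CC(C)(C)C(=O)O[C@H]1C=C[C@@H]2[C@](C)(CCCC2(C(=O)OC)C(=O)OC)[C@H]1/C=C/I
F5 | step 13 | [(R)-4-methoxy-2-methyl-4-oxobutyl]zinc bromide | Br[Zn]C[C@H](C)CC(=O)OC
F6 | step 13 | trimethyl (11E,13R)-8β-(pivaloyloxy)-17-norlabda-6,11-diene-15,18,19-trioate | CC(C)(C)C(=O)O[C@H]1C=C[C@@H]2[C@](C)(CCCC2(C(=O)OC)C(=O)OC)[C@H]1/C=C/[C@H](C)CC(=O)OC
F7 | step 18 | (13S)-labd-8(17)-ene-15,18,19-trioic acid | C=C1CC[C@@H]2[C@](C)(CCCC2(C(=O)O)C(=O)O)[C@H]1CC[C@H](C)CC(=O)O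
F8 | step 18 | (13S)-15,18-dimethoxy-15,18-dioxolabd-8(17)-en-19-oic acid | C=C1CC[C@@H]2[C@](C)(CCC[C@@]2(C(=O)O)C(=O)OC)[C@H]1CC[C@H](C)CC(=O)OC
F9 | step 18 | dimethyl (13S)-19-chloro-19-oxolabd-8(17)-ene-15,18-dioate | C=C1CC[C@@H]2[C@](C)(CCC[C@@]2(C(=O)Cl)C(=O)OC)[C@H]1CC[C@H](C)CC(=O)OC
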